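**Plan**
- Furanone numbering: O1, C2 (lactone C=O), C3 (acyl-bearing carbon), C4 (enol carbon), C5 (carbon bearing CH2OH). The retrosynthesis cuts C3–C4 of the ring first, then the O1–C2 ester bond, then the C12–C13 bond of the side chain.
- Enabling feature: C3 lies between the C2 lactone carbonyl and the exocyclic ketone, so it is a 1,3-dicarbonyl carbon nucleophile. C4–C5–CH2OH is a glyceric acid unit with C4 at the carboxyl level, and the O1–C2 ester is a ready tether, so one enolate acylation closes the ring with the whole acyl chain already in place.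
- Forward order: a copper-catalysed sp3–sp3 coupling gives (S)-14-methylhexadecanoic acid. Its acyl Meldrum's acid (a temporary ring) delivers the 3-oxoacyl group as an acylketene to O2 of methyl (S)-3-O-tritylglycerate. A fluoride-mediated Lacey–Dieckmann closure then makes the furanone, and acid removes the trityl group.
- Stereochemistry: C5 (S) comes from methyl (S)-glycerate acetonide and the chain centre (S) from (S)-1-bromo-2-methylbutane. No bond to either centre is made or broken.
- Helpers: the trityl ether keeps the primary oxygen out of acyl transfer and six-ring closure and is removed in the last step. The methyl ester is the leaving group of the closure. The Meldrum's acid ring leaves as acetone and CO2.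

Key step: step 6

Remark: the target is drawn as one enol tautomer of a 3-acyltetronic acid; the tautomers interconvert freely, so the route aims at this compound whichever tautomer is drawn.

**Step 1**
Reactants: 1 (S)-1-bromo-2-methylbutane; 2 12-bromododecanoic acid
Product: 5 (S)-14-methylhexadecanoic acid, via (S)-2-methylbutylmagnesium bromide 3 (not isolated), via chloromagnesium 12-bromododecanoate 4 (not isolated)
Conditions: (a) 1 (1.5 equiv), Mg turnings, THF, 40 °C; (b) 2, MeMgCl (1.0 equiv), THF, −20 °C; (c) Grignard solution added to the carboxylate, Li2CuCl4 (3 mol %), THF, −20 °C to rt; aq. HCl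
Reagents that add atoms: none
Why: Copper-catalysed cross-coupling of a primary alkyl Grignard reagent with a primary alkyl bromide (Kochi coupling) on the magnesium carboxylate of the bromo acid, which is inert to the Grignard reagent at low temperature; the stereocentre of 1 is one carbon removed from the C–Mg bond, takes no part, and should reach 5 with its S configuration intact.

**Step 2**
Reactants: 5 (S)-14-methylhexadecanoic acid; 6 Meldrum's acid (2,2-dimethyl-1,3-dioxane-4,6-dione)
Product: 7 5-[(14S)-1-hydroxy-14-methylhexadecylidene]-2,2-dimethyl-1,3-dioxane-4,6-dione (acyl Meldrum's acid, enol form)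
Conditions: DCC (1.1 equiv), DMAP (1.5 equiv), CH2Cl2, 0 °C to rt; filter; wash with aq. KHSO4; used crude
Reagents that add atoms: none
Why: Carbodiimide-mediated C-acylation of Meldrum's acid (Steglich-type activation of the acid, attack by the Meldrum's acid enolate), which should give the stable enol 7 as an acylketene precursor without touching the remote stereocentre.

**Step 3**
Reactants: 8 methyl (S)-2,2-dimethyl-1,3-dioxolane-4-carboxylate
Product: 9 methyl (S)-2,3-dihydroxypropanoate (methyl (S)-glycerate)
Conditions: Dowex 50W-X8 (H+ form), MeOH–H2O (95:5), rt; filter, evaporate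
Reagents that add atoms: none
Why: Acid-catalysed hydrolysis of the isopropylidene acetal, in which no bond at the stereocentre is broken, so the S configuration should be kept while the methanol solvent holds the methyl ester in place.

**Step 4**
Reactants: 9 methyl (S)-2,3-dihydroxypropanoate
Product: 10 methyl (S)-2-hydroxy-3-(trityloxy)propanoate
Conditions: TrCl (1.05 equiv), Et3N (1.5 equiv), DMAP (0.05 equiv), CH2Cl2, 0 °C to rt
Reagents that add atoms: trityl chloride, ClC(c1ccccc1)(c1ccccc1)c1ccccc1
Why: Selective O-tritylation (SN1-type etherification through the trityl cation) of the primary hydroxyl, the bulk of the trityl group discriminating against the secondary α-hydroxyl, which stays free for step 5.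

**Step 5**
Reactants: 7 acyl Meldrum's acid; 10 methyl (S)-2-hydroxy-3-(trityloxy)propanoate
Product: 12 methyl (2S)-2-{[(16S)-16-methyl-3-oxooctadecanoyl]oxy}-3-(trityloxy)propanoate, via acylketene 11 (not isolated)
Conditions: 7 (1.2 equiv), dry toluene, 100 °C, 2–3 h
Reagents that add atoms: none
Why: Thermal cycloreversion of the acyl Meldrum's acid releases acetone and CO2 and gives acylketene 11, which the secondary hydroxyl of 10 should trap as the β-keto ester (acylketene alcoholysis) under neutral conditions that leave the C2 stereocentre, the methyl ester and the trityl ether untouched.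

**Step 6**
Reactants: 12 methyl (2S)-2-{[(16S)-16-methyl-3-oxooctadecanoyl]oxy}-3-(trityloxy)propanoate
Product: 14 (5S)-4-hydroxy-3-[(14S)-14-methylhexadecanoyl]-5-[(trityloxy)methyl]furan-2(5H)-one, via tetrabutylammonium tetronate 13 (not isolated)
Conditions: Bu4NF (1.0 M in THF, 2.2 equiv), THF, 0 °C to rt; then cold 1 M aq. HCl, EtOAc
Reagents that add atoms: none
Why: Fluoride deprotonates the doubly activated methylene of the 3-oxoacyl ester (pKa near 11), the enolate carbon attacks the methyl ester carbonyl of the glycerate unit (made more electrophilic by its α-acyloxy group), methoxide leaves, and a second, irreversible deprotonation gives the delocalised tricarbonyl anion 13, which is protonated on work-up. This is a Lacey–Dieckmann cyclisation in its fluoride-mediated form, the established entry to 3-acyltetronic acids from α-(β-ketoacyloxy) esters. The furanone ring closes by a 5-exo-trig attack that forms the C3–C4 bond, with the O1–C2 ester already in place as the tether. No stereocentre is created: C5 is carried over from methyl (S)-glycerate and the chain centre from 1. The step needs enolisation at the 1,3-dicarbonyl methylene without deprotonation of C5–H, which would epimerise C5 or expel trityloxide by E1cB; the gap of more than ten pKa units between the two sites, the mild base, and the fact that the product anion cannot be deprotonated again at C5 should secure this. The trityl ether keeps the primary oxygen from taking over the acyl group, so a six-membered pyrandione cannot arise.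

**Step 7**
Reactants: 14 (5S)-4-hydroxy-3-[(14S)-14-methylhexadecanoyl]-5-[(trityloxy)methyl]furan-2(5H)-one
Product: 15 (5S)-4-hydroxy-5-(hydroxymethyl)-3-[(14S)-14-methylhexadecanoyl]furan-2(5H)-one (target)
Conditions: p-TsOH·H2O (0.2 equiv), MeOH–CH2Cl2 (1:1), rt; chromatography on silica (CHCl3–MeOH–AcOH)
Reagents that add atoms: none
Why: Acid-catalysed SN1 solvolysis of the trityl ether, the trityl cation being captured by methanol, should free the primary alcohol; the acyltetronic acid is stable to acid and neither stereocentre can epimerise under these conditions.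

**Compound list**
1 | (S)-1-bromo-2-methylbutane | CC[C@H](C)CBr | starting material
2 | 12-bromododecanoic acid | OC(=O)CCCCCCCCCCCBr | starting material
3 | (S)-2-methylbutylmagnesium bromide | CC[C@H](C)C[Mg]Br | intermediate
4 | chloromagnesium 12-bromododecanoate | BrCCCCCCCCCCCC(=O)O[Mg]Cl | intermediate
5 | (S)-14-methylhexadecanoic acid | CC[C@H](C)CCCCCCCCCCCCC(=O)O | intermediate
6 | Meldrum's acid (2,2-dimethyl-1,3-dioxane-4,6-dione) | CC1(C)OC(=O)CC(=O)O1 | starting material
7 | 5-[(14S)-1-hydroxy-14-methylhexadecylidene]-2,2-dimethyl-1,3-dioxane-4,6-dione | CC[C@H](C)CCCCCCCCCCCCC(O)=C1C(=O)OC(C)(C)OC1=O | intermediate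
8 | methyl (S)-2,2-dimethyl-1,3-dioxolane-4-carboxylate | COC(=O)[C@@H]1COC(C)(C)O1 | starting material
9 | methyl (S)-2,3-dihydroxypropanoate | COC(=O)[C@@H](O)CO | intermediate
10 | methyl (S)-2-hydroxy-3-(trityloxy)propanoate | COC(=O)[C@@H](O)COC(c1ccccc1)(c1ccccc1)c1ccccc1 | intermediate
11 | (16S)-16-methyloctadec-1-ene-1,3-dione (acylketene) | CC[C@H](C)CCCCCCCCCCCCC(=O)C=C=O | intermediate
12 | methyl (2S)-2-{[(16S)-16-methyl-3-oxooctadecanoyl]oxy}-3-(trityloxy)propanoate | CC[C@H](C)CCCCCCCCCCCCC(=O)CC(=O)O[C@@H](COC(c1ccccc1)(c1ccccc1)c1ccccc1)C(=O)OC | intermediate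
13 | tetrabutylammonium (5S)-3-[(14S)-14-methylhexadecanoyl]-2-oxo-5-[(trityloxy)methyl]-2,5-dihydrofuran-4-olate | CC[C@H](C)CCCCCCCCCCCCC(=O)C1=C([O-])[C@H](COC(c2ccccc2)(c2ccccc2)c2ccccc2)OC1=O.CCCC[N+](CCCC)(CCCC)CCCC | intermediate
14 | (5S)-4-hydroxy-3-[(14S)-14-methylhexadecanoyl]-5-[(trityloxy)methyl]furan-2(5H)-one | CC[C@H](C)CCCCCCCCCCCCC(=O)C1=C(O)[C@H](COC(c2ccccc2)(c2ccccc2)c2ccccc2)OC1=O | intermediate
15 | (5S)-4-hydroxy-5-(hydroxymethyl)-3-[(14S)-14-methylhexadecanoyl]furan-2(5H)-one | CC[C@H](C)CCCCCCCCCCCCC(=O)C1=C(O)[C@H](CO)OC1=O | target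

**Step count and risks**
Total step count: 7. Longest linear sequence: 5 steps (steps 1, 2, 5, 6, 7; the glycerate branch, steps 3, 4, 5, 6, 7, is equally long).

Steps most likely to fail:

Step 6. What may go wrong: deprotonation at C5–H competing with the enolate acylation, which would erode the configuration at C5 or expel trityloxide by E1cB, or incomplete closure. The fallback closes the same ring under neutral conditions before the acyl chain is attached. It sets out from 10. Transesterification with benzyl alcohol (Ti(OiPr)4 cat., toluene, 80 °C) should give benzyl (S)-2-hydroxy-3-(trityloxy)propanoate F1. Heating F1 with ketenylidenetriphenylphosphorane (Ph3P=C=C=O) in toluene should add the hydroxyl to the cumulated ylide to give the ester ylide benzyl (S)-2-{[(triphenylphosphoranylidene)acetyl]oxy}-3-(trityloxy)propanoate F2. F2 is not isolated and should close by intramolecular Wittig olefination of the benzyl ester carbonyl to (S)-4-(benzyloxy)-5-[(trityloxy)methyl]furan-2(5H)-one F3. Hydrogenolysis (H2, 5% Pd/C, EtOAc, rt, stopped once the benzyl group is gone) should give (S)-4-hydroxy-5-[(trityloxy)methyl]furan-2(5H)-one F4. Treatment of F4 with acid 5, DCC, DMAP and Et3N in CH2Cl2 should give the enol ester (S)-5-oxo-2-[(trityloxy)methyl]-2,5-dihydrofuran-3-yl (S)-14-methylhexadecanoate F5. F5 is not isolated; DMAP should shift its acyl group from O to C3, and the route is rejoined at 14.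

Step 5. What may go wrong: slow interception of the acylketene by the hindered, electron-poor secondary hydroxyl, so that the ketene self-condenses, and acid-promoted loss of the trityl group at 100 °C. The fallback reverses the order of bond formation. It sets out from 10, which is heated with Meldrum's acid 6 (toluene, 80 °C) to give the malonic half-ester 3-{[(S)-1-methoxy-1-oxo-3-(trityloxy)propan-2-yl]oxy}-3-oxopropanoic acid F6. Acid 5 is activated separately with 1,1'-carbonyldiimidazole (THF, rt) to 1-[(S)-14-methylhexadecanoyl]-1H-imidazole F7. C-acylation of the magnesium enolate of F6 (MgCl2, Et3N, MeCN–THF, rt) by F7 with loss of CO2 (Masamune–Brooks decarboxylative Claisen condensation) should return the route at 12.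

Step 1. What may go wrong: sluggish coupling with competing reduction and homocoupling of the β-branched Grignard reagent, and precipitation of the magnesium carboxylate. The fallback joins the chain by olefination. It sets out from 1, which with PPh3 (MeCN, 100 °C, sealed tube) should give [(S)-2-methylbutyl]triphenylphosphonium bromide F8. Ylide formation (NaN(SiMe3)2, THF, −78 °C) and Wittig reaction with commercial methyl 12-oxododecanoate should give methyl (12Z,14S)-14-methylhexadec-12-enoate F9; the alkene geometry is irrelevant. Diimide reduction (TsNHNH2, NaOAc, aq. DME, reflux), chosen because it cannot move the double bond into the allylic stereocentre, should give methyl (S)-14-methylhexadecanoate F10. Saponification (LiOH, THF–H2O; then HCl) returns the route at 5.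

**Further compounds**
F1 | step 6 | benzyl (S)-2-hydroxy-3-(trityloxy)propanoate | O=C(OCc1ccccc1)[C@@H](O)COC(c1ccccc1)(c1ccccc1)c1ccccc1
F2 | step 6 | benzyl (S)-2-{[(triphenylphosphoranylidene)acetyl]oxy}-3-(trityloxy)propanoate | O=C(OCc1ccccc1)[C@@H](OC(=O)C=P(c1ccccc1)(c1ccccc1)c1ccccc1)COC(c1ccccc1)(c1ccccc1)c1ccccc1
F3 | step 6 | (S)-4-(benzyloxy)-5-[(trityloxy)methyl]furan-2(5H)-one | O=C1C=C(OCc2ccccc2)[C@H](COC(c2ccccc2)(c2ccccc2)c2ccccc2)O1
F4 | step 6 | (S)-4-hydroxy-5-[(trityloxy)methyl]furan-2(5H)-one | O=C1C=C(O)[C@H](COC(c2ccccc2)(c2ccccc2)c2ccccc2)O1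
F5 | step 6 | (S)-5-oxo-2-[(trityloxy)methyl]-2,5-dihydrofuran-3-yl (S)-14-methylhexadecanoate | CC[C@H](C)CCCCCCCCCCCCC(=O)OC1=CC(=O)O[C@H]1COC(c2ccccc2)(c2ccccc2)c2ccccc2
F6 | step 5 | 3-{[(S)-1-methoxy-1-oxo-3-(trityloxy)propan-2-yl]oxy}-3-oxopropanoic acid | COC(=O)[C@@H](OC(=O)CC(=O)O)COC(c1ccccc1)(c1ccccc1)c1ccccc1
F7 | step 5 | 1-[(S)-14-methylhexadecanoyl]-1H-imidazole | CC[C@H](C)CCCCCCCCCCCCC(=O)n1ccnc1
F8 | step 1 | [(S)-2-methylbutyl]triphenylphosphonium bromide | CC[C@H](C)C[P+](c1ccccc1)(c1ccccc1)c1ccccc1.[Br-]
F9 | step 1 | methyl (12Z,14S)-14-methylhexadec-12-enoate | CC[C@H](C)/C=C\CCCCCCCCCCC(=O)OC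
F10 | step 1 | methyl (S)-14-methylhexadecanoate | CC[C@H](C)CCCCCCCCCCCCC(=O)OC
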